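**Plan**

- Retrosynthesis (quinic acid locants): cut the two cinnamate C–O bonds (caffeoyl at O3, p-coumaroyl at O4), tie O5 and CO2H together as the γ-lactone, then cut C1–C2 of the cyclohexane.
- Enabling feature: C1 is a tertiary α-hydroxy-acid carbon between the two ring CH2 groups (C2, C6), with its CO2H cis-1,3 to O5. This is the retron of a benzilic ester ring contraction of a cycloheptane-1,2-dione in which O5 is the built-in alkoxide (8-oxabicyclo[3.2.1]octane hemiketal → 6-oxabicyclo[3.2.1]octan-7-one).
- Forward: 2-deoxy-L-ribose → 1,8-nonadiene → RCM to the seven-membered carbocycle → 1,2-dione → transannular hemiketal → contraction to the cyclohexane carrying the lactone bridge → acetonide off, O3 then O4 acylation, acid hydrolysis.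
- Stereochemistry: C3 and C4 are bought with the sugar, C5 is set by a tartrate allylboronate (reagent control), and C1 is relayed from C5 through the temporary O5–C(=O) bridge. The diol centres made on the way to the dione are destroyed and need no control.

Key step: step 10

Remark: the given SMILES is read as the 3-O-caffeoyl-4-O-p-coumaroyl ester of (−)-quinic acid (O3 cis to O4; O5 trans to O4 and cis to CO2H; 1-OH trans to CO2H... i.e. cis to O3), and these locants are used throughout.

**Route**

Step 1
Reactants: 1 2-deoxy-L-ribose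
Product: 2 2-deoxy-3,4-O-isopropylidene-L-erythro-pentopyranose (lactol, anomer mixture)
Conditions: 2-methoxypropene, PPTS (cat.), EtOAc, 0 °C → rt
Reagents that add atoms: 2-methoxypropene, C=C(C)OC
Why: Kinetic transacetalisation (acetonide formation) should place the isopropylidene on the cis-3,4-diol of the pyranose form and leave the lactol free; no stereocenter is set.

Step 2
Reactants: 2 2-deoxy-3,4-O-isopropylidene-L-erythro-pentopyranose
Product: 3 [(4S,5R)-2,2-dimethyl-5-(prop-2-en-1-yl)-1,3-dioxolan-4-yl]methanol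
Conditions: Ph3PCH3Br (2.5 equiv), KOtBu (2.5 equiv), THF, 0 °C → reflux
Reagents that add atoms: methyltriphenylphosphonium bromide, C[P+](c1ccccc1)(c1ccccc1)c1ccccc1.[Br-]
Why: Wittig methylenation of the open-chain aldehyde in equilibrium with the lactol should give the terminal alkene with the two sugar stereocenters untouched.

Step 3
Reactants: 3 [(4S,5R)-2,2-dimethyl-5-(prop-2-en-1-yl)-1,3-dioxolan-4-yl]methanol
Product: 4 (4R,5R)-2,2-dimethyl-5-(prop-2-en-1-yl)-1,3-dioxolane-4-carbaldehyde
Conditions: Dess–Martin periodinane, CH2Cl2, 0 °C → rt; used crude at once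
Reagents that add atoms: none
Why: Dess–Martin oxidation of the primary alcohol under base-free conditions should keep the epimerisable cis-α-alkoxy aldehyde intact.

Step 4
Reactants: 4 (4R,5R)-2,2-dimethyl-5-(prop-2-en-1-yl)-1,3-dioxolane-4-carbaldehyde
Product: 5 (1R)-1-[(4S,5R)-2,2-dimethyl-5-(prop-2-en-1-yl)-1,3-dioxolan-4-yl]but-3-en-1-ol
Conditions: (S,S)-diisopropyl tartrate allylboronate (1.5 equiv), 4 Å MS, toluene, −78 °C; aqueous work-up
Reagents that add atoms: diisopropyl (4S,5S)-2-allyl-1,3,2-dioxaborolane-4,5-dicarboxylate, C=CCB1O[C@H](C(=O)OC(C)C)[C@@H](C(=O)OC(C)C)O1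
Why: Roush asymmetric allylboration through a chair six-membered transition state: the (S,S)-reagent should deliver allyl to the re face, setting the (1R) carbinol syn (threo) to the dioxolane oxygen (later O5 trans to O4) by reagent control over the modest Felkin (anti) bias of the aldehyde.

Step 5
Reactants: 5 (1R)-1-[(4S,5R)-2,2-dimethyl-5-(prop-2-en-1-yl)-1,3-dioxolan-4-yl]but-3-en-1-ol
Product: 6 tert-butyl({(1R)-1-[(4R,5R)-2,2-dimethyl-5-(prop-2-en-1-yl)-1,3-dioxolan-4-yl]but-3-en-1-yl}oxy)dimethylsilane
Conditions: TBSOTf, 2,6-lutidine, CH2Cl2, −78 → 0 °C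
Reagents that add atoms: tert-butyldimethylsilyl triflate, CC(C)(C)[Si](C)(C)OS(=O)(=O)C(F)(F)F
Why: Silylation of the hindered secondary alcohol with the silyl triflate should mask O5 through the oxidation steps and leave it releasable by fluoride.

Step 6
Reactants: 6 tert-butyl({(1R)-1-[(4R,5R)-2,2-dimethyl-5-(prop-2-en-1-yl)-1,3-dioxolan-4-yl]but-3-en-1-yl}oxy)dimethylsilane
Product: 7 tert-butyl{[(3aR,4R,8aR)-2,2-dimethyl-3a,5,8,8a-tetrahydro-4H-cyclohepta[d][1,3]dioxol-4-yl]oxy}dimethylsilane (cis-fused; OTBS trans to the neighbouring acetonide oxygen)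
Conditions: Grubbs II (3 mol %), CH2Cl2 (0.005 M), 40 °C
Reagents that add atoms: none
Why: Ring-closing metathesis of the 1,8-diene should close the cycloheptene readily because the cis-dioxolane holds both chains on one side.

Step 7
Reactants: 7 tert-butyl{[(3aR,4R,8aR)-2,2-dimethyl-3a,5,8,8a-tetrahydro-4H-cyclohepta[d][1,3]dioxol-4-yl]oxy}dimethylsilane
Product: 8 (3aR,4R,8aR)-4-[(tert-butyldimethylsilyl)oxy]-2,2-dimethylhexahydro-4H-cyclohepta[d][1,3]dioxole-6,7-diol (cis-diol, either face)
Conditions: OsO4 (2 mol %), NMO (1.5 equiv), acetone/H2O 4:1, rt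
Reagents that add atoms: osmium tetroxide (catalytic oxygen carrier), O=[Os](=O)(=O)=O; N-methylmorpholine N-oxide, C[N+]1([O-])CCOCC1; water, O
Why: Upjohn syn-dihydroxylation of the only alkene; the two new carbinol centres are erased in step 8, so facial selectivity is irrelevant.

Step 8
Reactants: 8 (3aR,4R,8aR)-4-[(tert-butyldimethylsilyl)oxy]-2,2-dimethylhexahydro-4H-cyclohepta[d][1,3]dioxole-6,7-diol
Product: 9 (3aR,4R,8aR)-4-[(tert-butyldimethylsilyl)oxy]-2,2-dimethyltetrahydro-4H-cyclohepta[d][1,3]dioxole-6,7-dione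
Conditions: IBX (3 equiv), DMSO, rt
Reagents that add atoms: none
Why: IBX oxidises vicinal diols to 1,2-diketones without C–C cleavage and under neutral conditions, which should spare the β-silyloxy and β-acetal oxygens.

Step 9
Reactants: 9 (3aR,4R,8aR)-4-[(tert-butyldimethylsilyl)oxy]-2,2-dimethyltetrahydro-4H-cyclohepta[d][1,3]dioxole-6,7-dione
Product: 11 1-hydroxy-3,4-(isopropylidenedioxy)-8-oxabicyclo[3.2.1]octan-7-one (bridged hemiketal; OH on the bridgehead next to the ketone, acetonide on the three-carbon bridge anti to the oxygen bridge), via 4-hydroxy-2,2-dimethyltetrahydro-4H-cyclohepta[d][1,3]dioxole-6,7-dione 10 (not isolated)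
Conditions: HF·pyridine, pyridine, THF, 0 °C → rt
Reagents that add atoms: none
Why: Buffered fluoride desilylation frees the C5–OH, which should add transannularly (5-exo-trig) to the distal carbonyl of the electrophilic 1,2-dione (the proximal one would need a four-membered ring), the new hemiketal centre being dictated by the bridge.

Step 10
Reactants: 11 1-hydroxy-3,4-(isopropylidenedioxy)-8-oxabicyclo[3.2.1]octan-7-one
Product: 12 3,4-O-isopropylidene-1,5-quinide (quinic acid 1,5-lactone 3,4-acetonide)
Conditions: KHMDS (1.05 equiv), THF, −78 → 0 °C; then AcOH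
Reagents that add atoms: none
Why: Proposed new method: deprotonation of the bridgehead hemiketal OH gives an alkoxide whose C–CH2 bond (hemiketal carbon to the CH2 of the three-carbon bridge) shifts to the neighbouring ketone carbon while the alkoxide collapses to a lactone C=O, so the hemiketal carbon leaves the carbocycle as the carboxyl carbon and the seven-membered ring becomes the cyclohexane (an intramolecular benzilic ester, α-ketol-type 1,2-shift). The closest known reactions are the benzilic acid and benzilic ester ring contractions of cyclic 1,2-diones with external hydroxide or alkoxide and the base- or Lewis-acid-promoted α-ketol rearrangements; new here is a transannular ring alkoxide on a cycloheptane-1,2-dione. No ring is closed by cyclisation: the six-membered carbocycle forms by the suprafacial 1,2-carbon shift through a three-centre transition state, and the five-membered oxygen ring (O5, C5, C6, C1, carboxyl carbon) is carried over from the hemiketal as the γ-lactone. The one new stereocenter, C1, is fixed by that bridge: the carboxyl carbon stays bonded to O5, so CO2 must end cis to O5 and the new tertiary OH (the former ketone oxygen) trans to it, which is the quinic acid configuration, while C3, C4 and C5 are not touched. The step needs the shift to outrun reopening of the hemiketal, enolisation with β-elimination and retro-aldol cleavage; the bicycle should secure this because it masks one carbonyl (no acidic CH2 next to the acetonide), holds O− and C=O nearly syn-periplanar for K+ chelation with the migrating bond almost perpendicular to the carbonyl plane, and leaves only one carbon able to migrate, and the alkoxide is formed stoichiometrically at low temperature.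

Step 11
Reactants: 12 3,4-O-isopropylidene-1,5-quinide
Product: 13 1,5-quinide (1,3,4-trihydroxy-6-oxabicyclo[3.2.1]octan-7-one; 3-OH equatorial, 4-OH axial)
Conditions: TFA/H2O 9:1, 0 °C → rt, short; evaporate
Reagents that add atoms: none
Why: Acid-catalysed acetal hydrolysis should free the cis-3,4-diol while the γ-lactone, which is stable to brief aqueous acid, keeps O5 and CO2H protected.

Step 12
Reactants: 14 caffeic acid
Product: 15 3,4-di-O-acetylcaffeic acid
Conditions: Ac2O, pyridine, DMAP (cat.), 0 °C → rt; then H2O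
Reagents that add atoms: acetic anhydride, CC(=O)OC(C)=O
Why: Acetylation of both phenols (any mixed anhydride at the acid is hydrolysed on work-up) masks the catechol for acid chloride chemistry.

Step 13
Reactants: 13 1,5-quinide; 15 3,4-di-O-acetylcaffeic acid
Product: 17 3-O-(3,4-di-O-acetylcaffeoyl)-1,5-quinide, via 3,4-di-O-acetylcaffeoyl chloride 16 (not isolated)
Conditions: 15, (COCl)2, DMF (cat.), CH2Cl2, 0 °C → rt, evaporate; then 13, 2-aminoethyl diphenylborinate (10 mol %), i-Pr2NEt, MeCN, 0 °C → rt
Reagents that add atoms: none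
Why: Borinic acid-catalysed regioselective acylation of a cis-1,2-diol: the catalyst should bind the cis-3,4-diol as a tetracoordinate borinate that reacts with the acid chloride at the equatorial O3, leaving the axial 4-OH and the tertiary 1-OH free.

Step 14
Reactants: 18 p-coumaric acid
Product: 19 4-O-acetyl-p-coumaric acid
Conditions: Ac2O, pyridine, DMAP (cat.), 0 °C → rt; then H2O
Reagents that add atoms: acetic anhydride, CC(=O)OC(C)=O
Why: Acetylation of the phenol masks it for acid chloride chemistry.

Step 15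
Reactants: 17 3-O-(3,4-di-O-acetylcaffeoyl)-1,5-quinide; 19 4-O-acetyl-p-coumaric acid
Product: 21 3-O-(3,4-di-O-acetylcaffeoyl)-4-O-(4-O-acetyl-p-coumaroyl)-1,5-quinide, via 4-O-acetyl-p-coumaroyl chloride 20 (not isolated)
Conditions: 19, (COCl)2, DMF (cat.), CH2Cl2, 0 °C → rt, evaporate; then 17, pyridine, DMAP (cat.), CH2Cl2, 0 °C → rt (1.2 equiv of 20)
Reagents that add atoms: none
Why: DMAP-catalysed esterification of the remaining axial 4-OH should be much faster than acylation of the tertiary 1-OH next to the lactone carbonyl, which is spared by limiting the acid chloride.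

Step 16
Reactants: 21 3-O-(3,4-di-O-acetylcaffeoyl)-4-O-(4-O-acetyl-p-coumaroyl)-1,5-quinide
Product: 22 3-O-caffeoyl-4-O-p-coumaroylquinic acid (target)
Conditions: 1 M aq. HCl/THF 1:4, rt (to 40 °C if slow)
Reagents that add atoms: water, O
Why: Acid-catalysed hydrolysis should open the strained γ-lactone and cleave the three aryl acetates, which are far more labile than the two secondary cinnamates, and acid is chosen because acyl migration among O3, O4 and O5 is base-promoted.

**Compound list**

1 | 2-deoxy-L-ribose (open-chain form drawn) | O=CC[C@@H](O)[C@@H](O)CO | starting material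
2 | 2-deoxy-3,4-O-isopropylidene-L-erythro-pentopyranose | OC1C[C@H]2OC(C)(C)O[C@H]2CO1 | intermediate
3 | [(4S,5R)-2,2-dimethyl-5-(prop-2-en-1-yl)-1,3-dioxolan-4-yl]methanol | C=CC[C@H]1OC(C)(C)O[C@H]1CO | intermediate
4 | (4R,5R)-2,2-dimethyl-5-(prop-2-en-1-yl)-1,3-dioxolane-4-carbaldehyde | C=CC[C@H]1OC(C)(C)O[C@H]1C=O | intermediate
5 | (1R)-1-[(4S,5R)-2,2-dimethyl-5-(prop-2-en-1-yl)-1,3-dioxolan-4-yl]but-3-en-1-ol | C=CC[C@H]1OC(C)(C)O[C@H]1[C@H](O)CC=C | intermediate
6 | TBS ether of 5 | C=CC[C@H]1OC(C)(C)O[C@H]1[C@H](O[Si](C)(C)C(C)(C)C)CC=C | intermediate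
7 | (3aR,4R,8aR)-4-(TBSO)-2,2-dimethyl-3a,5,8,8a-tetrahydro-4H-cyclohepta[d][1,3]dioxole | C1=CC[C@H]2OC(C)(C)O[C@H]2[C@H](O[Si](C)(C)C(C)(C)C)C1 | intermediate
8 | (3aR,4R,8aR)-4-(TBSO)-2,2-dimethylhexahydro-4H-cyclohepta[d][1,3]dioxole-6,7-diol (cis-diol, either face) | OC1C[C@H]2OC(C)(C)O[C@H]2[C@H](O[Si](C)(C)C(C)(C)C)CC1O | intermediate
9 | (3aR,4R,8aR)-4-(TBSO)-2,2-dimethyltetrahydro-4H-cyclohepta[d][1,3]dioxole-6,7-dione | O=C1C[C@H]2OC(C)(C)O[C@H]2[C@H](O[Si](C)(C)C(C)(C)C)CC1=O | intermediate
10 | 4-hydroxy-2,2-dimethyltetrahydro-4H-cyclohepta[d][1,3]dioxole-6,7-dione (configuration as in 9) | O=C1C[C@H]2OC(C)(C)O[C@H]2[C@H](O)CC1=O | intermediate (not isolated)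
11 | 1-hydroxy-3,4-(isopropylidenedioxy)-8-oxabicyclo[3.2.1]octan-7-one (bridged hemiketal) | O=C1C[C@@H]2[C@@H]3OC(C)(C)O[C@@H]3C[C@@]1(O)O2 | intermediate
12 | 3,4-O-isopropylidene-1,5-quinide | O=C1O[C@@H]2C[C@@]1(O)C[C@H]3OC(C)(C)O[C@@H]23 | intermediate
13 | 1,5-quinide | O=C1O[C@@H]2C[C@@]1(O)C[C@@H](O)[C@H]2O | intermediate
14 | caffeic acid | O=C(O)/C=C/c1ccc(O)c(O)c1 | starting material
15 | 3,4-di-O-acetylcaffeic acid | CC(=O)Oc1ccc(/C=C/C(=O)O)cc1OC(C)=O | intermediate
16 | 3,4-di-O-acetylcaffeoyl chloride | CC(=O)Oc1ccc(/C=C/C(=O)Cl)cc1OC(C)=O | intermediate (not isolated)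
17 | 3-O-(3,4-di-O-acetylcaffeoyl)-1,5-quinide | O=C1O[C@@H]2C[C@@]1(O)C[C@@H](OC(=O)/C=C/c3ccc(OC(C)=O)c(OC(C)=O)c3)[C@H]2O | intermediate
18 | p-coumaric acid | O=C(O)/C=C/c1ccc(O)cc1 | starting material
19 | 4-O-acetyl-p-coumaric acid | CC(=O)Oc1ccc(/C=C/C(=O)O)cc1 | intermediate
20 | 4-O-acetyl-p-coumaroyl chloride | CC(=O)Oc1ccc(/C=C/C(=O)Cl)cc1 | intermediate (not isolated)
21 | 3-O-(3,4-di-O-acetylcaffeoyl)-4-O-(4-O-acetyl-p-coumaroyl)-1,5-quinide | O=C1O[C@@H]2C[C@@]1(O)C[C@@H](OC(=O)/C=C/c3ccc(OC(C)=O)c(OC(C)=O)c3)[C@H]2OC(=O)/C=C/c1ccc(OC(C)=O)cc1 | intermediate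
22 | 3-O-caffeoyl-4-O-p-coumaroylquinic acid | O=C(/C=C/c1ccc(O)cc1)O[C@H]1[C@H](O)C[C@](O)(C(=O)O)C[C@H]1OC(=O)/C=C/c1ccc(O)c(O)c1 | target

**Count**

Total steps: 16. Longest linear sequence: 14 (steps 1–11, 13, 15, 16).

**Steps most likely to fail**

1. Step 10 (proposed new method). The hemiketal alkoxide may reopen faster than its carbon shifts; the open 5-oxido-dione can then enolise and lose the acetal oxygen by E1cB, or cleave between C5 and C6 by retro-aldol. The fallback sets out from 9, with the silyl ether kept so that no O5 alkoxide can form. The established hydroxide-mediated benzilic acid rearrangement of a cyclic 1,2-dione (KOH, aq. dioxane, rt) should contract the ring to the 1-hydroxy acid as a pair of C1 epimers, the wanted one being 5-O-TBS-3,4-O-isopropylidenequinic acid F1. TBAF in THF would then give 3,4-O-isopropylidenequinic acid F2. Lactonisation (TsOH cat., toluene, reflux) closes only the epimer whose CO2H is cis to O5 and returns to the route at 12; the C1 epimer stays an acid and is removed by a bicarbonate wash.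

2. Step 8. During the double oxidation the dione can enolise, with β-elimination of the silyloxy or acetal oxygen towards a tropolone-type product, or be dehydrogenated further by excess IBX. The fallback sets out from 7 and bypasses 8. Ruthenium-catalysed ketohydroxylation (RuCl3 cat., Oxone, NaHCO3, EtOAc/MeCN/H2O) should give the acyloin 4-(TBSO)-6-hydroxy-2,2-dimethylhexahydro-4H-cyclohepta[d][1,3]dioxol-7-one F3 (or its regioisomer, which converges). One short Dess–Martin oxidation at 0 °C then returns to the route at 9.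

3. Step 13. Discrimination between the equatorial 3-OH and the axial 4-OH may be incomplete, or the 3-mono-ester may migrate to O4 under the basic conditions, which would scramble the two acyl groups. The fallback sets out from 13. Selective silylation of the equatorial 3-OH (TBSCl, imidazole, DMF, 0 °C) should give 3-O-TBS-1,5-quinide F4. Acylation of the 4-OH with 20 (pyridine, DMAP) gives 3-O-TBS-4-O-(4-O-acetyl-p-coumaroyl)-1,5-quinide F5. Acidic desilylation (HF·pyridine, THF) gives 4-O-(4-O-acetyl-p-coumaroyl)-1,5-quinide F6. Acylation of its 3-OH with 16 (pyridine, CH2Cl2, −20 °C) returns to the route at 21.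

**Further compounds**

F1 | step 10 | 5-O-TBS-3,4-O-isopropylidenequinic acid | OC(=O)[C@]1(O)C[C@H]2OC(C)(C)O[C@H]2[C@H](O[Si](C)(C)C(C)(C)C)C1
F2 | step 10 | 3,4-O-isopropylidenequinic acid | OC(=O)[C@]1(O)C[C@H]2OC(C)(C)O[C@H]2[C@H](O)C1
F3 | step 8 | 4-(TBSO)-6-hydroxy-2,2-dimethylhexahydro-4H-cyclohepta[d][1,3]dioxol-7-one (carbinol configuration open) | O=C1C[C@H]2OC(C)(C)O[C@H]2[C@H](O[Si](C)(C)C(C)(C)C)CC1O
F4 | step 13 | 3-O-TBS-1,5-quinide | O=C1O[C@@H]2C[C@@]1(O)C[C@@H](O[Si](C)(C)C(C)(C)C)[C@H]2O
F5 | step 13 | 3-O-TBS-4-O-(4-O-acetyl-p-coumaroyl)-1,5-quinide | O=C1O[C@@H]2C[C@@]1(O)C[C@@H](O[Si](C)(C)C(C)(C)C)[C@H]2OC(=O)/C=C/c1ccc(OC(C)=O)cc1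
F6 | step 13 | 4-O-(4-O-acetyl-p-coumaroyl)-1,5-quinide | O=C1O[C@@H]2C[C@@]1(O)C[C@@H](O)[C@H]2OC(=O)/C=C/c1ccc(OC(C)=O)cc1
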